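**Retrosynthetic overview** (core numbering: lactone C1(=O)–C2H2–C3H(Oa)–C4(CH3)(O)–C5H2–C6(CH3)(Ob)–C7H2–C8H(CH3)–C9H2–diene; peroxide Oa–Ob)
1. Target 25 ⇒ Negishi sp2–sp2 coupling of iodoalkene peroxylactone 19 with alkenyl iodide 22; the cation-sensitive diene is installed last.
2. 19 ⇒ acid lactonisation of the C3 acetic acid arm onto a C4 exo-methylene in dioxane 17; the γ-lactone is the second ring, and C4–O and the C4 methyl appear together.
3. 17 ⇒ one-pot (3+3) annulation that forms C5–C6 and Oa–C3 and closes the 1,2-dioxane (first ring) from silyl peroxyketal 9 and (R)-mesyloxy allylsilane 15.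
4. Enabling feature: in the 1,2-dioxane ring, C6 is a ketone-level carbon bound to Ob–Oa (a latent peroxycarbenium with electrophilic carbon and nucleophilic distal oxygen), and C5–C4–C3 is a 2-substituted allyl unit (C4 methyl carried as exo-methylene, C5 as allylsilane terminus, C3 as allylic carbinol carbon).
5. 9 comes from pent-1-en-4-yne by carboalumination, cross-metathesis and asymmetric conjugate addition (sets C8); 15 comes from (R)-malic acid.

Key step: step 11

Remark on the chemistry: compounds 1, 4, 10 and 20 are taken as commercial. Compounds 8 and 9 are carried as mixtures of epimers at the ketal carbon, which is planarised in step 11. The enantiomer and aryl groups of the IDPi catalyst in step 11 are to be fixed by a screen, and the 6R-selective one is meant.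

**Step 1**
Reactants: 1 pent-1-en-4-yne
Product: 3 (E)-1-iodo-2-methylpenta-1,4-diene, via alkenylalane 2 (not isolated)
Conditions: Me3Al, Cp2ZrCl2 (0.25 equiv), CH2Cl2, 0 °C → rt; then I2, THF, −30 °C
Reagents that add atoms: trimethylaluminium C[Al](C)C; iodine II
Why: Negishi zirconium-catalysed carboalumination adds Me and Al syn across the terminal alkyne with Al at the terminus, the isolated vinyl group staying inert, and iodinolysis with retention should give the E-iodoalkene.

**Step 2**
Reactants: 3 (E)-1-iodo-2-methylpenta-1,4-diene; 4 but-3-en-2-one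
Product: 5 (3E,6E)-7-iodo-6-methylhepta-3,6-dien-2-one
Conditions: 4 (3 equiv), (H2IMes)(Cl)2Ru=CH(2-iPrOC6H4) (second-generation Hoveyda–Grubbs catalyst, 3 mol %), CH2Cl2, 40 °C
Reagents that add atoms: none
Why: Olefin cross-metathesis between the terminal allyl-type olefin and the electron-poor enone partner should give the E-enone, the trisubstituted iodoalkene being too hindered to enter the cycle.

**Step 3**
Reactants: 5 (3E,6E)-7-iodo-6-methylhepta-3,6-dien-2-one
Product: 6 (4R,6E)-7-iodo-4,6-dimethylhept-6-en-2-one
Conditions: MeMgBr, CuBr·SMe2 (5 mol %), Josiphos-type ligand (C5H5)Fe[C5H3(PPh2)CH(CH3)PCy2] (6 mol %, enantiomer giving 4R), tBuOMe, −78 °C; then aq. NH4Cl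
Reagents that add atoms: methylmagnesium bromide C[Mg]Br
Why: Copper-catalysed asymmetric conjugate addition of the Grignard reagent to an acyclic E-enone sets the C8 methyl stereocentre under control of the chiral ferrocenyl diphosphine, and the low temperature should spare the iodoalkene and the doubly allylic CH2.

**Step 4**
Reactants: 6 (4R,6E)-7-iodo-4,6-dimethylhept-6-en-2-one
Product: 7 (1E,4R)-1-iodo-6,6-dimethoxy-2,4-dimethylhept-1-ene
Conditions: HC(OMe)3, MeOH, TsOH·H2O (cat.), rt
Reagents that add atoms: trimethyl orthoformate COC(OC)OC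
Why: Acid-catalysed ketalisation driven by the orthoformate as water scavenger leaves the stereocentre and the iodoalkene untouched.

**Step 5**
Reactants: 7 (1E,4R)-1-iodo-6,6-dimethoxy-2,4-dimethylhept-1-ene
Product: 8 (1E,4R)-6-hydroperoxy-1-iodo-6-methoxy-2,4-dimethylhept-1-ene (both epimers at C6)
Conditions: anhydrous H2O2 in Et2O (1.5 equiv), CSA (cat.), −20 → 0 °C
Reagents that add atoms: hydrogen peroxide OO
Why: Acid-catalysed perhydrolysis of a ketal exchanges one methoxy group for hydroperoxide through the oxocarbenium ion, and limiting the peroxide should hold the reaction at the α-methoxy hydroperoxide.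

**Step 6**
Reactants: 8 (1E,4R)-6-hydroperoxy-1-iodo-6-methoxy-2,4-dimethylhept-1-ene
Product: 9 (1E,4R)-1-iodo-6-methoxy-2,4-dimethyl-6-[(triethylsilyl)peroxy]hept-1-ene (both epimers at C6)
Conditions: Et3SiCl, imidazole, DMF, 0 °C
Reagents that add atoms: chlorotriethylsilane CC[Si](Cl)(CC)CC
Why: O-silylation of the hydroperoxide under basic conditions protects the peroxide and keeps the acid-labile ketal intact.

**Step 7**
Reactants: 10 (R)-malic acid
Product: 11 2-[(4R)-2,2-dimethyl-5-oxo-1,3-dioxolan-4-yl]acetic acid
Conditions: 2,2-dimethoxypropane, TsOH·H2O (cat.), rt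
Reagents that add atoms: 2,2-dimethoxypropane COC(C)(C)OC
Why: The α-hydroxy acid unit is tied up selectively as the 1,3-dioxolan-4-one, which differentiates the two carboxyl groups without touching the stereocentre.

**Step 8**
Reactants: 11 2-[(4R)-2,2-dimethyl-5-oxo-1,3-dioxolan-4-yl]acetic acid
Product: 12 tert-butyl 2-[(4R)-2,2-dimethyl-5-oxo-1,3-dioxolan-4-yl]acetate
Conditions: tert-butyl 2,2,2-trichloroacetimidate, BF3·OEt2 (cat.), CH2Cl2/cyclohexane, rt
Reagents that add atoms: tert-butyl 2,2,2-trichloroacetimidate CC(C)(C)OC(=N)C(Cl)(Cl)Cl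
Why: Acid-catalysed tert-butylation of the free carboxylic acid by the imidate is mild enough to keep the dioxolanone.

**Step 9**
Reactants: 12 tert-butyl 2-[(4R)-2,2-dimethyl-5-oxo-1,3-dioxolan-4-yl]acetate
Product: 14 tert-butyl (3R)-3-hydroxy-4-[(trimethylsilyl)methyl]pent-4-enoate, via bis(silylmethyl) carbinol 13 (not isolated)
Conditions: Me3SiCH2MgCl, CeCl3, THF, −78 °C → rt; then silica gel, CH2Cl2
Reagents that add atoms: (trimethylsilyl)methylmagnesium chloride C[Si](C)(C)C[Mg]Cl
Why: Double addition of the weakly basic organocerium reagent to the activated dioxolanone carbonyl (acetone is lost after the first addition, the hindered tert-butyl ester is spared) and acid-induced Peterson elimination give the 2-substituted allylsilane with the malic acid stereocentre retained.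

**Step 10**
Reactants: 14 tert-butyl (3R)-3-hydroxy-4-[(trimethylsilyl)methyl]pent-4-enoate
Product: 15 tert-butyl (3R)-3-[(methylsulfonyl)oxy]-4-[(trimethylsilyl)methyl]pent-4-enoate
Conditions: MsCl, Et3N, CH2Cl2, −40 °C; used at once without chromatography
Reagents that add atoms: methanesulfonyl chloride CS(=O)(=O)Cl
Why: Sulfonylation on oxygen keeps the C3 configuration, and cold handling should suppress ionisation and E1cB loss of the allylic β-mesyloxy ester.

**Step 11**
Reactants: 9 (1E,4R)-1-iodo-6-methoxy-2,4-dimethyl-6-[(triethylsilyl)peroxy]hept-1-ene; 15 tert-butyl (3R)-3-[(methylsulfonyl)oxy]-4-[(trimethylsilyl)methyl]pent-4-enoate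
Product: 17 tert-butyl 2-[(3S,6R)-6-[(2R,4E)-5-iodo-2,4-dimethylpent-4-en-1-yl]-6-methyl-4-methylidene-1,2-dioxan-3-yl]acetate, via silyl peroxide 16 (not isolated)
Conditions: chiral N-triflyl imidodiphosphorimidate (IDPi) acid (5 mol %), 15 (1.5 equiv), toluene, −78 °C; then TBAF (1.2 equiv), THF, −78 → 0 °C
Reagents that add atoms: none
Why: Proposed new method: the silylium form of the IDPi acid (generated in the flask from the acid and allylsilane 15) abstracts methoxide from 9 to give a triethylsilylperoxycarbenium ion paired with the confined chiral anion, which 15 attacks through its CH2= terminus (Hosomi–Sakurai addition with loss of Me3Si) to form C5–C6 in 16; fluoride then frees the peroxide anion, which displaces the allylic mesylate in a 6-exo-tet SN2 reaction to form Oa–C3 and close the 1,2-dioxane. The closest known reaction types are Lewis acid-mediated allylation of monoperoxyketals through peroxycarbenium ions, annulations with 2-(silylmethyl)allyl conjunctive reagents, intramolecular alkylation of hydroperoxides by sulfonates, and confined-acid silylium catalysis that tells the two small alkyl groups of ketone-derived silyloxocarbenium ion pairs apart. C6 is set by the catalyst (face selection between CH3 and the CH2R chain, which no substrate element can distinguish), and C3 is set by inversion of the (R)-mesylate, so no stereochemical information has to pass between the two centres. The step needs attack by the allylsilane and not by the iodoalkene on the cation (secured by the deactivating iodine and the excess of 15), desilylation and not capture of the β-silyl cation by the peroxide oxygen (secured by the small Me3Si group), and substitution and not E1cB loss of mesylate (secured by the allylically activated intramolecular geometry and the low basicity of the peroxide anion).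

**Step 12**
Reactants: 17 tert-butyl 2-[(3S,6R)-6-[(2R,4E)-5-iodo-2,4-dimethylpent-4-en-1-yl]-6-methyl-4-methylidene-1,2-dioxan-3-yl]acetate
Product: 19 (3R,4aS,7aS)-3-[(2R,4E)-5-iodo-2,4-dimethylpent-4-en-1-yl]-3,4a-dimethyl-4,4a,7,7a-tetrahydro-3H-furo[3,2-c][1,2]dioxin-6-one (iodoalkene peroxylactone), via carboxylic acid 18 (not isolated)
Conditions: TFA/CH2Cl2 (1:4), 0 °C → rt
Reagents that add atoms: none
Why: TFA cleaves the tert-butyl ester and protonates the exo-methylene in the Markovnikov sense, and the tertiary C4 cation is captured by the carboxyl group tethered at C3, which can only reach the same face, so the cis-fused γ-lactone (4S) and the C4 methyl are formed together (acid-mediated lactonisation of a γ,δ-unsaturated acid).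

**Step 13**
Reactants: 20 but-2-yn-1-ylbenzene
Product: 22 [(2E)-3-iodobut-2-en-1-yl]benzene, via alkenylzirconocene 21 (not isolated)
Conditions: Cp2Zr(H)Cl (1.6 equiv), THF, 50 °C; then I2, 0 °C
Reagents that add atoms: iodine II
Why: Hydrozirconation (syn addition of Zr–H) under equilibrating conditions should place zirconium on the less hindered, methyl-bearing alkyne carbon, and iodinolysis with retention gives the iodoalkene with iodine trans to the benzylic CH2.

**Step 14**
Reactants: 22 [(2E)-3-iodobut-2-en-1-yl]benzene; 19 iodoalkene peroxylactone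
Product: 25 (3R,4aS,7aS)-3,4a-dimethyl-3-[(2R,4E,6E)-2,4,6-trimethyl-8-phenylocta-4,6-dien-1-yl]-4,4a,7,7a-tetrahydro-3H-furo[3,2-c][1,2]dioxin-6-one (CNP0272658.1), via alkenyllithium 23 (not isolated), via alkenylzinc chloride 24 (not isolated)
Conditions: 22, tBuLi (2.1 equiv), Et2O, −78 °C; ZnCl2, THF; then 19, Pd(PPh3)4 (5 mol %), THF, 0 °C → rt
Reagents that add atoms: none
Why: Iodine–lithium exchange, transmetalation to zinc and Negishi coupling catalysed by zerovalent palladium join the two alkenyl units with retention of both double-bond geometries under neutral conditions that a dialkyl peroxide and a lactone should tolerate.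

**Compound list**
1 | pent-1-en-4-yne | C=CCC#C | starting material
2 | (E)-dimethyl(2-methylpenta-1,4-dien-1-yl)alane | C=CC/C(C)=C/[Al](C)C | intermediate
3 | (E)-1-iodo-2-methylpenta-1,4-diene | C=CC/C(C)=C/I | intermediate
4 | but-3-en-2-one (methyl vinyl ketone) | CC(=O)C=C | starting material
5 | (3E,6E)-7-iodo-6-methylhepta-3,6-dien-2-one | CC(=O)/C=C/C/C(C)=C/I | intermediate
6 | (4R,6E)-7-iodo-4,6-dimethylhept-6-en-2-one | CC(=O)C[C@H](C)C/C(C)=C/I | intermediate
7 | (1E,4R)-1-iodo-6,6-dimethoxy-2,4-dimethylhept-1-ene | COC(C)(OC)C[C@H](C)C/C(C)=C/I | intermediate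
8 | (1E,4R)-6-hydroperoxy-1-iodo-6-methoxy-2,4-dimethylhept-1-ene (both epimers at C6) | COC(C)(OO)C[C@H](C)C/C(C)=C/I | intermediate
9 | (1E,4R)-1-iodo-6-methoxy-2,4-dimethyl-6-[(triethylsilyl)peroxy]hept-1-ene (both epimers at C6) | COC(C)(OO[Si](CC)(CC)CC)C[C@H](C)C/C(C)=C/I | intermediate
10 | (R)-malic acid | O[C@H](CC(=O)O)C(=O)O | starting material
11 | 2-[(4R)-2,2-dimethyl-5-oxo-1,3-dioxolan-4-yl]acetic acid | CC1(C)O[C@H](CC(=O)O)C(=O)O1 | intermediate
12 | tert-butyl 2-[(4R)-2,2-dimethyl-5-oxo-1,3-dioxolan-4-yl]acetate | CC1(C)O[C@H](CC(=O)OC(C)(C)C)C(=O)O1 | intermediate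
13 | tert-butyl (3R)-3,4-dihydroxy-5-(trimethylsilyl)-4-[(trimethylsilyl)methyl]pentanoate | CC(C)(C)OC(=O)C[C@@H](O)C(O)(C[Si](C)(C)C)C[Si](C)(C)C | intermediate
14 | tert-butyl (3R)-3-hydroxy-4-[(trimethylsilyl)methyl]pent-4-enoate | CC(C)(C)OC(=O)C[C@@H](O)C(=C)C[Si](C)(C)C | intermediate
15 | tert-butyl (3R)-3-[(methylsulfonyl)oxy]-4-[(trimethylsilyl)methyl]pent-4-enoate | CC(C)(C)OC(=O)C[C@@H](OS(C)(=O)=O)C(=C)C[Si](C)(C)C | intermediate
16 | tert-butyl (3R,6R,8R,10E)-11-iodo-6,8,10-trimethyl-4-methylidene-3-[(methylsulfonyl)oxy]-6-[(triethylsilyl)peroxy]undec-10-enoate | CC(C)(C)OC(=O)C[C@@H](OS(C)(=O)=O)C(=C)C[C@](C)(OO[Si](CC)(CC)CC)C[C@H](C)C/C(C)=C/I | intermediate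
17 | tert-butyl 2-[(3S,6R)-6-[(2R,4E)-5-iodo-2,4-dimethylpent-4-en-1-yl]-6-methyl-4-methylidene-1,2-dioxan-3-yl]acetate | I/C=C(\C)C[C@@H](C)C[C@]1(C)CC(=C)[C@H](CC(=O)OC(C)(C)C)OO1 | intermediate
18 | 2-[(3S,6R)-6-[(2R,4E)-5-iodo-2,4-dimethylpent-4-en-1-yl]-6-methyl-4-methylidene-1,2-dioxan-3-yl]acetic acid | I/C=C(\C)C[C@@H](C)C[C@]1(C)CC(=C)[C@H](CC(=O)O)OO1 | intermediate
19 | (3R,4aS,7aS)-3-[(2R,4E)-5-iodo-2,4-dimethylpent-4-en-1-yl]-3,4a-dimethyl-4,4a,7,7a-tetrahydro-3H-furo[3,2-c][1,2]dioxin-6-one (core numbering 3S,4S,6R) | I/C=C(\C)C[C@@H](C)C[C@]1(C)C[C@]2(C)OC(=O)C[C@@H]2OO1 | intermediate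
20 | but-2-yn-1-ylbenzene | CC#CCc1ccccc1 | starting material
21 | chlorobis(cyclopentadienyl)[(2E)-4-phenylbut-2-en-2-yl]zirconium (Zr trans to the benzylic CH2; cyclopentadienyl rings drawn σ-bonded) | C/C(=C\Cc1ccccc1)[Zr](Cl)(C1C=CC=C1)C1C=CC=C1 | intermediate
22 | [(2E)-3-iodobut-2-en-1-yl]benzene | C/C(I)=C\Cc1ccccc1 | intermediate
23 | [(2Z)-4-phenylbut-2-en-2-yl]lithium (Li trans to the benzylic CH2) | C/C([Li])=C\Cc1ccccc1 | intermediate
24 | chloro[(2E)-4-phenylbut-2-en-2-yl]zinc (Zn trans to the benzylic CH2) | C/C([Zn]Cl)=C\Cc1ccccc1 | intermediate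
25 | (3R,4aS,7aS)-3,4a-dimethyl-3-[(2R,4E,6E)-2,4,6-trimethyl-8-phenylocta-4,6-dien-1-yl]-4,4a,7,7a-tetrahydro-3H-furo[3,2-c][1,2]dioxin-6-one (core numbering 3S,4S,6R,8R) | CC(=C\Cc1ccccc1)/C=C(\C)C[C@@H](C)C[C@]1(C)C[C@]2(C)OC(=O)C[C@@H]2OO1 | target

**Step count:** 14 steps in total. The longest linear sequence is 9 steps (steps 1–6, 11, 12 and 14).

**Steps most likely to fail**

Step 11 (Proposed new method). The risks are:
- weak face discrimination between methyl and the chain at the peroxycarbenium carbon;
- capture of the β-silyl cation by the peroxide oxygen, leading to a five-membered peroxide;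
- cyclisation of the iodoalkene onto the cation;
- elimination of mesylate before ring closure.

The fallback uses known chemistry and gives up catalyst control of C6. It sets out from 8 and 15 and comes back at 17. Hydroperoxy ketal 8 is alkylated on oxygen by mesylate 15 (CsOH·H2O, DMF, 0 °C; SN2 with inversion, the established alkylation of α-alkoxy hydroperoxides by sulfonates) to give the mixed peroxyketal F1. TMSOTf in CH2Cl2 at −78 °C then ionises the ketal, and the tethered allylsilane closes the dioxane by intramolecular Hosomi–Sakurai attack on the peroxycarbenium ion, a known cyclisation mode of unsaturated peroxyketals. This should give 17 together with its C6 epimer F2. The two are ring diastereomers and are to be separated by chromatography before step 12.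

Step 12. The risk is acid-induced heterolysis of the tertiary C6–O or allylic C3–O bond of the peroxide, or migration of the exo double bond without closure. The fallback avoids the free cation. It sets out from 17 and comes back at 19. The tert-butyl ester is removed under non-protic conditions (TMSOTf, 2,6-lutidine, CH2Cl2, then aqueous work-up) and acid 18 is isolated. Hg(OAc)2 in CH2Cl2 adds carboxylate and mercury across the exo-methylene to give the cis-fused lactone organomercurial F3. Alkaline NaBH4 at 0 °C replaces mercury by hydrogen, as in peroxymercuration–demercuration routes to cyclic peroxides, to give 19; the iodoalkene should survive.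

Step 14. The risk is cleavage of the O–O bond by the low-valent metal or by the organozinc reagent, or base-induced β-elimination that opens the peroxylactone. The fallback changes the nucleophile to a boronate and the transmetalation to a base-mediated one. It sets out from 22 and comes back at 25. Iodide 22 is converted (tBuLi, Et2O, −78 °C; then 2-isopropoxy-4,4,5,5-tetramethyl-1,3,2-dioxaborolane) into the alkenyl pinacol boronate F4. Suzuki–Miyaura coupling of F4 with 19 (Pd(dppf)Cl2, K3PO4, THF/H2O, rt) should give 25 with retention of both alkene geometries.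

**Further compounds**
F1 | step 11 | tert-butyl (3S)-3-{[(4R,6E)-7-iodo-2-methoxy-4,6-dimethylhept-6-en-2-yl]peroxy}-4-[(trimethylsilyl)methyl]pent-4-enoate | COC(C)(OO[C@@H](CC(=O)OC(C)(C)C)C(=C)C[Si](C)(C)C)C[C@H](C)C/C(C)=C/I
F2 | step 11 | tert-butyl 2-[(3S,6S)-6-[(2R,4E)-5-iodo-2,4-dimethylpent-4-en-1-yl]-6-methyl-4-methylidene-1,2-dioxan-3-yl]acetate | I/C=C(\C)C[C@@H](C)C[C@@]1(C)CC(=C)[C@H](CC(=O)OC(C)(C)C)OO1
F3 | step 12 | acetoxymercuriomethyl analogue of 19 (CH2HgOAc in place of the C4 methyl, same ring configuration) | I/C=C(\C)C[C@@H](C)C[C@]1(C)C[C@]2(C[Hg]OC(C)=O)OC(=O)C[C@@H]2OO1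
F4 | step 14 | 4,4,5,5-tetramethyl-2-[(2Z)-4-phenylbut-2-en-2-yl]-1,3,2-dioxaborolane (boron trans to the benzylic CH2) | C/C(B1OC(C)(C)C(C)(C)O1)=C\Cc1ccccc1
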